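**Retrosynthetic overview**
- Target ⇐ fluoride desilylation of its hepta-silyl ether ⇐ aldol condensation of a methyl-ketone cycloadduct with 4-silyloxybenzaldehyde. The 4-hydroxycinnamoyl unit is added after the cycloaddition so that the diene partner carries no enone.
- Cyclohexene core with all three stereocentres ⇐ enantioselective endo Diels–Alder of a tetra-silylated chalcone with a 1-aryl-3-methylbuta-1,3-diene under chiral silylium imidodiphosphorimidate catalysis (metal-free Lewis acid organocatalysis; proposed new step).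
- Chalcone ⇐ aryllithium (from 5-bromoresorcinol by C2 iodination, silylation, prenylation) + Weinreb cinnamamide (from 2,4-dihydroxybenzaldehyde by Horner–Wadsworth–Emmons).
- Diene ⇐ Suzuki coupling of 3-iodo-2,4-disilyloxyacetophenone with an (E)-dienylboronate made from 2-methylbut-1-en-3-yne.
- Ring order: the three benzene rings are bought intact; the cyclohexene is the only ring made and is closed in the Diels–Alder step.

Assumption: the SMILES is taken as the definition of the target, so the aroyl ring is 3,5-dihydroxy-4-prenylphenyl (no hydroxyl ortho to the ketone) and the cyclohexene is (1R,2S,6S) with C1 the carbon bearing the aroyl group.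

Abbreviations: TBSO = tert-butyldimethylsilyloxy; TBSCl = tert-butyldimethylsilyl chloride; IDPi = BINOL-derived imidodiphosphorimidate Brønsted acid with N-trifluoromethylsulfonyl groups.

**Step 1**
Reactants: 1 5-bromobenzene-1,3-diol
Product: 2 5-bromo-2-iodobenzene-1,3-diol
Conditions: I2, NaHCO3, H2O/THF, 0 °C → rt
Reagents that add atoms: iodine, II
Why: Electrophilic aromatic iodination of the resorcinol monoanion goes to the carbon between the two hydroxyls, as for resorcinol itself, and the other activated positions are flanked by bromine.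

**Step 2**
Reactants: 2 5-bromo-2-iodobenzene-1,3-diol
Product: 3 5-bromo-2-iodo-1,3-bis(TBSO)benzene
Conditions: TBSCl, imidazole, DMF, rt
Reagents that add atoms: tert-butyldimethylsilyl chloride, CC(C)(C)[Si](C)(C)Cl
Why: Imidazole-promoted silyl ether formation protects both phenols with the one group that survives every later organometallic and Lewis acid step.

**Step 3**
Reactants: 3 5-bromo-2-iodo-1,3-bis(TBSO)benzene; 4 1-bromo-3-methylbut-2-ene (prenyl bromide)
Product: 6 5-bromo-2-(3-methylbut-2-en-1-yl)-1,3-bis(TBSO)benzene, via aryl Grignard 5 (not isolated)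
Conditions: i-PrMgCl·LiCl, THF, −40 °C; then CuI (10 mol %), 4, −40 → 0 °C
Reagents that add atoms: none
Why: Iodine–magnesium exchange is much faster at C–I than at C–Br and is helped by the two ortho oxygens, and copper-catalysed SN2 allylic substitution of the aryl Grignard on prenyl bromide gives the linear prenyl arene.

**Step 4**
Reactants: 7 2,4-dihydroxybenzaldehyde
Product: 8 2,4-bis(TBSO)benzaldehyde
Conditions: TBSCl, imidazole, DMF, rt
Reagents that add atoms: tert-butyldimethylsilyl chloride, CC(C)(C)[Si](C)(C)Cl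
Why: Standard phenol silylation; silyloxy groups are weaker donors than alkoxy groups, which keeps the later enone electrophilic.

**Step 5**
Reactants: 8 2,4-bis(TBSO)benzaldehyde; 9 diethyl [2-(methoxy(methyl)amino)-2-oxoethyl]phosphonate
Product: 10 (E)-3-[2,4-bis(TBSO)phenyl]-N-methoxy-N-methylprop-2-enamide
Conditions: LiCl, DBU, MeCN, rt
Reagents that add atoms: none
Why: Horner–Wadsworth–Emmons olefination under Masamune–Roush conditions gives the E-configured Weinreb cinnamamide without touching the aryl silyl ethers.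

**Step 6**
Reactants: 6 5-bromo-2-(3-methylbut-2-en-1-yl)-1,3-bis(TBSO)benzene; 10 (E)-3-[2,4-bis(TBSO)phenyl]-N-methoxy-N-methylprop-2-enamide
Product: 12 (E)-1-[3,5-bis(TBSO)-4-(3-methylbut-2-en-1-yl)phenyl]-3-[2,4-bis(TBSO)phenyl]prop-2-en-1-one, via aryllithium 11 (not isolated)
Conditions: t-BuLi (2 equiv), THF, −78 °C; then 10, −78 → −30 °C; H2O
Reagents that add atoms: none
Why: Bromine–lithium exchange followed by 1,2-addition to the Weinreb amide (Weinreb ketone synthesis) gives a chelated tetrahedral intermediate that cannot over-add and releases the E-chalcone on quench.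

**Step 7**
Reactants: 13 1-(2,4-dihydroxyphenyl)ethanone
Product: 14 1-(2,4-dihydroxy-3-iodophenyl)ethanone
Conditions: I2, HIO3, EtOH/H2O, 40 °C
Reagents that add atoms: iodine, II; iodic acid, OI(=O)=O
Why: Oxidative electrophilic iodination with iodine and iodic acid is expected to iodinate resacetophenone at C3 between the two hydroxyls (the 5-iodo isomer is the likely by-product and would be removed by crystallisation), and it uses every iodine atom.

**Step 8**
Reactants: 14 1-(2,4-dihydroxy-3-iodophenyl)ethanone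
Product: 15 1-[2,4-bis(TBSO)-3-iodophenyl]ethanone
Conditions: TBSCl, imidazole, DMAP (cat.), DMF, 50 °C
Reagents that add atoms: tert-butyldimethylsilyl chloride, CC(C)(C)[Si](C)(C)Cl
Why: Silyl ether formation, with warming and DMAP to silylate the hydrogen-bonded hydroxyl next to the ketone.

**Step 9**
Reactants: 16 2-methylbut-1-en-3-yne; 17 pinacolborane
Product: 18 (E)-4,4,5,5-tetramethyl-2-(3-methylbuta-1,3-dien-1-yl)-1,3,2-dioxaborolane
Conditions: Cp2Zr(H)Cl (5 mol %), Et3N (10 mol %), neat, 60 °C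
Reagents that add atoms: none
Why: Zirconium-catalysed syn hydroboration of the terminal alkyne, which reacts far faster than the 1,1-disubstituted alkene, places boron on the terminal carbon and gives the E-dienylboronate.

**Step 10**
Reactants: 15 1-[2,4-bis(TBSO)-3-iodophenyl]ethanone; 18 (E)-4,4,5,5-tetramethyl-2-(3-methylbuta-1,3-dien-1-yl)-1,3,2-dioxaborolane
Product: 19 1-[2,4-bis(TBSO)-3-[(E)-3-methylbuta-1,3-dien-1-yl]phenyl]ethanone
Conditions: Pd(OAc)2 (5 mol %), SPhos (10 mol %), K3PO4, toluene/H2O 10:1, 40 °C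
Reagents that add atoms: none
Why: Suzuki–Miyaura coupling with a biaryl phosphine handles the di-ortho-substituted iodide at 40 °C, which keeps the E geometry and the aryl silyl ethers intact.

**Step 11**
Reactants: 12 (E)-1-[3,5-bis(TBSO)-4-(3-methylbut-2-en-1-yl)phenyl]-3-[2,4-bis(TBSO)phenyl]prop-2-en-1-one; 19 1-[2,4-bis(TBSO)-3-[(E)-3-methylbuta-1,3-dien-1-yl]phenyl]ethanone
Product: 20 [(1R,2S,6S)-2-[3-acetyl-2,6-bis(TBSO)phenyl]-6-[2,4-bis(TBSO)phenyl]-4-methylcyclohex-3-en-1-yl][3,5-bis(TBSO)-4-(3-methylbut-2-en-1-yl)phenyl]methanone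
Conditions: (S,S)-IDPi (5 mol %), (2-methylallyl)SiMe2t-Bu (15 mol %), 12 : 19 = 1 : 1.5, CH2Cl2, −60 → −30 °C
Reagents that add atoms: none
Why: Proposed new method: the silylium ion formed in situ from the chiral imidodiphosphorimidate acid and the allylsilane O-silylates the chalcone carbonyl of 12 (diene 19 has no enone, and its hindered aryl methyl ketone binds only reversibly) to give a silyloxyallyl cation paired with the confined chiral anion, and this lowered LUMO reacts with the 1-aryl-3-methylbutadiene in a concerted asynchronous endo [4+2] in which the diene CH2 bonds first to the β-carbon (fixing the regiochemistry), the E-enone gives the 1,6-trans and the endo carbonyl the 1,2-cis relationship, and the anion pocket blocks one enone face so that C1, C2 and C6 are set together as (1R,2S,6S) (the sense of induction cannot be predicted, so the catalyst antipode is fixed in a test run); closest known reaction type: silylium–imidodiphosphorimidate (Lewis acid organocatalysis) Diels–Alder reactions of cinnamate esters with cyclopentadiene and simple acyclic dienes, not yet shown for chalcones or for 1-aryl-3-methylbuta-1,3-dienes.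

**Step 12**
Reactants: 20 [(1R,2S,6S)-2-[3-acetyl-2,6-bis(TBSO)phenyl]-6-[2,4-bis(TBSO)phenyl]-4-methylcyclohex-3-en-1-yl][3,5-bis(TBSO)-4-(3-methylbut-2-en-1-yl)phenyl]methanone; 21 4-(TBSO)benzaldehyde
Product: 25 [(1R,2S,6S)-2-[2,6-bis(TBSO)-3-[(E)-3-[4-(TBSO)phenyl]prop-2-enoyl]phenyl]-6-[2,4-bis(TBSO)phenyl]-4-methylcyclohex-3-en-1-yl][3,5-bis(TBSO)-4-(3-methylbut-2-en-1-yl)phenyl]methanone, via lithium enolate 22 (not isolated), via lithium aldolate 23 (not isolated), via mesylate 24 (not isolated)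
Conditions: LiN(SiMe3)2, THF, −78 °C; then 21; then MsCl, Et3N, −78 → 0 °C
Reagents that add atoms: none
Why: Kinetic deprotonation takes the methyl ketone and leaves the hindered C1 methine alone, and aldol addition to the non-enolisable aldehyde followed by mesylation and E1cB elimination (Claisen–Schmidt-type aldol condensation) gives the E-chalcone without touching the three stereocentres.

**Step 13**
Reactants: 25 [(1R,2S,6S)-2-[2,6-bis(TBSO)-3-[(E)-3-[4-(TBSO)phenyl]prop-2-enoyl]phenyl]-6-[2,4-bis(TBSO)phenyl]-4-methylcyclohex-3-en-1-yl][3,5-bis(TBSO)-4-(3-methylbut-2-en-1-yl)phenyl]methanone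
Product: 26 [(1R,2S,6S)-6-(2,4-dihydroxyphenyl)-2-[2,6-dihydroxy-3-[(E)-3-(4-hydroxyphenyl)prop-2-enoyl]phenyl]-4-methylcyclohex-3-en-1-yl][3,5-dihydroxy-4-(3-methylbut-2-en-1-yl)phenyl]methanone
Conditions: Bu4NF, AcOH, THF, 0 °C
Reagents that add atoms: none
Why: Fluoride desilylation buffered with acetic acid cleaves all seven aryl silyl ethers while avoiding both acid (prenyl–phenol cyclisation, ketalisation) and strong base (flavanone closure, C1 epimerisation), so the stereocentres stay as set.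

**Compound list**

1 | 5-bromobenzene-1,3-diol | Oc1cc(O)cc(Br)c1 | starting material
2 | 5-bromo-2-iodobenzene-1,3-diol | Oc1cc(Br)cc(O)c1I | intermediate
3 | 5-bromo-2-iodo-1,3-bis(TBSO)benzene | CC(C)(C)[Si](C)(C)Oc1cc(Br)cc(O[Si](C)(C)C(C)(C)C)c1I | intermediate
4 | 1-bromo-3-methylbut-2-ene (prenyl bromide) | CC(C)=CCBr | starting material
5 | [4-bromo-2,6-bis(TBSO)phenyl]magnesium chloride | CC(C)(C)[Si](C)(C)Oc1cc(Br)cc(O[Si](C)(C)C(C)(C)C)c1[Mg]Cl | intermediate
6 | 5-bromo-2-(3-methylbut-2-en-1-yl)-1,3-bis(TBSO)benzene | CC(C)=CCc1c(O[Si](C)(C)C(C)(C)C)cc(Br)cc1O[Si](C)(C)C(C)(C)C | intermediate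
7 | 2,4-dihydroxybenzaldehyde | O=Cc1ccc(O)cc1O | starting material
8 | 2,4-bis(TBSO)benzaldehyde | O=Cc1ccc(O[Si](C)(C)C(C)(C)C)cc1O[Si](C)(C)C(C)(C)C | intermediate
9 | diethyl [2-(methoxy(methyl)amino)-2-oxoethyl]phosphonate | CCOP(=O)(CC(=O)N(C)OC)OCC | starting material
10 | (E)-3-[2,4-bis(TBSO)phenyl]-N-methoxy-N-methylprop-2-enamide | CON(C)C(=O)/C=C/c1ccc(O[Si](C)(C)C(C)(C)C)cc1O[Si](C)(C)C(C)(C)C | intermediate
11 | [3,5-bis(TBSO)-4-(3-methylbut-2-en-1-yl)phenyl]lithium | [Li]c1cc(O[Si](C)(C)C(C)(C)C)c(CC=C(C)C)c(O[Si](C)(C)C(C)(C)C)c1 | intermediate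
12 | (E)-1-[3,5-bis(TBSO)-4-(3-methylbut-2-en-1-yl)phenyl]-3-[2,4-bis(TBSO)phenyl]prop-2-en-1-one | CC(C)=CCc1c(O[Si](C)(C)C(C)(C)C)cc(C(=O)/C=C/c2ccc(O[Si](C)(C)C(C)(C)C)cc2O[Si](C)(C)C(C)(C)C)cc1O[Si](C)(C)C(C)(C)C | intermediate
13 | 1-(2,4-dihydroxyphenyl)ethanone | CC(=O)c1ccc(O)cc1O | starting material
14 | 1-(2,4-dihydroxy-3-iodophenyl)ethanone | CC(=O)c1ccc(O)c(I)c1O | intermediate
15 | 1-[2,4-bis(TBSO)-3-iodophenyl]ethanone | CC(=O)c1ccc(O[Si](C)(C)C(C)(C)C)c(I)c1O[Si](C)(C)C(C)(C)C | intermediate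
16 | 2-methylbut-1-en-3-yne | C#CC(C)=C | starting material
17 | pinacolborane (4,4,5,5-tetramethyl-1,3,2-dioxaborolane) | CC1(C)OBOC1(C)C | starting material
18 | (E)-4,4,5,5-tetramethyl-2-(3-methylbuta-1,3-dien-1-yl)-1,3,2-dioxaborolane | CC(=C)/C=C/B1OC(C)(C)C(C)(C)O1 | intermediate
19 | 1-[2,4-bis(TBSO)-3-[(E)-3-methylbuta-1,3-dien-1-yl]phenyl]ethanone | CC(=O)c1ccc(O[Si](C)(C)C(C)(C)C)c(/C=C/C(C)=C)c1O[Si](C)(C)C(C)(C)C | intermediate
20 | [(1R,2S,6S)-2-[3-acetyl-2,6-bis(TBSO)phenyl]-6-[2,4-bis(TBSO)phenyl]-4-methylcyclohex-3-en-1-yl][3,5-bis(TBSO)-4-(3-methylbut-2-en-1-yl)phenyl]methanone | CC(C)=CCc1c(O[Si](C)(C)C(C)(C)C)cc(C(=O)[C@H]2[C@@H](c3c(O[Si](C)(C)C(C)(C)C)ccc(C(C)=O)c3O[Si](C)(C)C(C)(C)C)C=C(C)C[C@@H]2c2ccc(O[Si](C)(C)C(C)(C)C)cc2O[Si](C)(C)C(C)(C)C)cc1O[Si](C)(C)C(C)(C)C | intermediate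
21 | 4-(TBSO)benzaldehyde | O=Cc1ccc(O[Si](C)(C)C(C)(C)C)cc1 | starting material
22 | lithium enolate of the methyl ketone of 20 | CC(C)=CCc1c(O[Si](C)(C)C(C)(C)C)cc(C(=O)[C@H]2[C@@H](c3c(O[Si](C)(C)C(C)(C)C)ccc(C(=C)O[Li])c3O[Si](C)(C)C(C)(C)C)C=C(C)C[C@@H]2c2ccc(O[Si](C)(C)C(C)(C)C)cc2O[Si](C)(C)C(C)(C)C)cc1O[Si](C)(C)C(C)(C)C | intermediate
23 | lithium aldolate from 22 and 21 (either configuration at the new carbinol carbon) | CC(C)=CCc1c(O[Si](C)(C)C(C)(C)C)cc(C(=O)[C@H]2[C@@H](c3c(O[Si](C)(C)C(C)(C)C)ccc(C(=O)CC(O[Li])c4ccc(O[Si](C)(C)C(C)(C)C)cc4)c3O[Si](C)(C)C(C)(C)C)C=C(C)C[C@@H]2c2ccc(O[Si](C)(C)C(C)(C)C)cc2O[Si](C)(C)C(C)(C)C)cc1O[Si](C)(C)C(C)(C)C | intermediate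
24 | β-mesyloxy ketone from 23 | CC(C)=CCc1c(O[Si](C)(C)C(C)(C)C)cc(C(=O)[C@H]2[C@@H](c3c(O[Si](C)(C)C(C)(C)C)ccc(C(=O)CC(OS(C)(=O)=O)c4ccc(O[Si](C)(C)C(C)(C)C)cc4)c3O[Si](C)(C)C(C)(C)C)C=C(C)C[C@@H]2c2ccc(O[Si](C)(C)C(C)(C)C)cc2O[Si](C)(C)C(C)(C)C)cc1O[Si](C)(C)C(C)(C)C | intermediate
25 | hepta-TBS ether of the target: [(1R,2S,6S)-2-[2,6-bis(TBSO)-3-[(E)-3-[4-(TBSO)phenyl]prop-2-enoyl]phenyl]-6-[2,4-bis(TBSO)phenyl]-4-methylcyclohex-3-en-1-yl][3,5-bis(TBSO)-4-(3-methylbut-2-en-1-yl)phenyl]methanone | CC(C)=CCc1c(O[Si](C)(C)C(C)(C)C)cc(C(=O)[C@H]2[C@@H](c3c(O[Si](C)(C)C(C)(C)C)ccc(C(=O)/C=C/c4ccc(O[Si](C)(C)C(C)(C)C)cc4)c3O[Si](C)(C)C(C)(C)C)C=C(C)C[C@@H]2c2ccc(O[Si](C)(C)C(C)(C)C)cc2O[Si](C)(C)C(C)(C)C)cc1O[Si](C)(C)C(C)(C)C | intermediate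
26 | [(1R,2S,6S)-6-(2,4-dihydroxyphenyl)-2-[2,6-dihydroxy-3-[(E)-3-(4-hydroxyphenyl)prop-2-enoyl]phenyl]-4-methylcyclohex-3-en-1-yl][3,5-dihydroxy-4-(3-methylbut-2-en-1-yl)phenyl]methanone | CC(C)=CCc1c(O)cc(C(=O)[C@H]2[C@@H](c3c(O)ccc(C(=O)/C=C/c4ccc(O)cc4)c3O)C=C(C)C[C@@H]2c2ccc(O)cc2O)cc1O | target

**Totals**

Total step count: 13. Longest linear sequence: 7 steps (steps 1, 2, 3, 6, 11, 12, 13).

**Three steps most likely to fail**

Step 11 (the proposed new cycloaddition). The risks are poor turnover with the bulky silyl ethers next to the diene, formation of the exo adduct, and low enantioselectivity. The fallback uses known iminium-ion catalysis on the enal analogue of the dienophile; it sets out from aldehyde 8 and comes back at 20. Wittig reaction of 8 with (triphenylphosphoranylidene)acetaldehyde (toluene, 80 °C) gives (E)-3-[2,4-bis(TBSO)phenyl]prop-2-enal F1. F1 and diene 19 are combined with (5S)-5-benzyl-2,2,3-trimethylimidazolidin-4-one hydrochloride (first-generation imidazolidinone, 20 mol %) in MeCN/H2O 95:5 at rt. The amine condenses only with the aldehyde, and the endo Diels–Alder reaction of the E-iminium ion on the face anti to the benzyl group gives (1R,2S,6S)-2-[3-acetyl-2,6-bis(TBSO)phenyl]-6-[2,4-bis(TBSO)phenyl]-4-methylcyclohex-3-ene-1-carbaldehyde F2. Aryllithium 11 (from 6 and t-BuLi as in step 6) is added at −78 °C to the aldehyde of F2, which reacts far faster than the hindered aryl methyl ketone, to give the secondary carbinol F3 (both carbinol epimers). Dess–Martin periodinane oxidation of F3 gives 20. This costs two extra steps.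

Step 12 (late aldol condensation). The risks are silyl shift from the ortho silyloxy group to the lithium enolate, retro-aldol, and epimerisation at C1. The fallback sets out from 20 and comes back at 25, using a covalent boron enolate and a separate dehydration. Soft enolisation of the methyl ketone with Bu2BOTf and i-Pr2NEt (CH2Cl2, −78 °C) gives the dibutylboron enolate F4. Addition of 21 and non-oxidative work-up gives the isolated β-hydroxy ketone F5. Dehydration with MsCl and Et3N (through mesylate 24) then gives 25.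

Step 3 (exchange and prenylation between two silyloxy groups). The risks are silyl migration from oxygen to the metalated carbon, sluggish alkylation of the hindered Grignard, and some branched (SN2′) product. The fallback sets out from 2 and comes back at 6, reversing the order of protection and C–C coupling. Stille coupling of unprotected 2 with tributyl(3-methylbut-2-en-1-yl)stannane (Pd(PPh3)4, DMF, 60 °C) engages only the C–I bond and gives 5-bromo-2-(3-methylbut-2-en-1-yl)benzene-1,3-diol F6. Silylation (TBSCl, imidazole, DMF) gives 6.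

**Further compounds**

F1 | step 11 | (E)-3-[2,4-bis(TBSO)phenyl]prop-2-enal | O=C/C=C/c1ccc(O[Si](C)(C)C(C)(C)C)cc1O[Si](C)(C)C(C)(C)C
F2 | step 11 | (1R,2S,6S)-2-[3-acetyl-2,6-bis(TBSO)phenyl]-6-[2,4-bis(TBSO)phenyl]-4-methylcyclohex-3-ene-1-carbaldehyde | O=C[C@H]1[C@@H](c2c(O[Si](C)(C)C(C)(C)C)ccc(C(C)=O)c2O[Si](C)(C)C(C)(C)C)C=C(C)C[C@@H]1c1ccc(O[Si](C)(C)C(C)(C)C)cc1O[Si](C)(C)C(C)(C)C
F3 | step 11 | [(1R,2S,6S)-2-[3-acetyl-2,6-bis(TBSO)phenyl]-6-[2,4-bis(TBSO)phenyl]-4-methylcyclohex-3-en-1-yl][3,5-bis(TBSO)-4-(3-methylbut-2-en-1-yl)phenyl]methanol (both carbinol epimers) | CC(C)=CCc1c(O[Si](C)(C)C(C)(C)C)cc(C(O)[C@H]2[C@@H](c3c(O[Si](C)(C)C(C)(C)C)ccc(C(C)=O)c3O[Si](C)(C)C(C)(C)C)C=C(C)C[C@@H]2c2ccc(O[Si](C)(C)C(C)(C)C)cc2O[Si](C)(C)C(C)(C)C)cc1O[Si](C)(C)C(C)(C)C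
F4 | step 12 | dibutylboron enolate of the methyl ketone of 20 | CC(C)=CCc1c(O[Si](C)(C)C(C)(C)C)cc(C(=O)[C@H]2[C@@H](c3c(O[Si](C)(C)C(C)(C)C)ccc(C(=C)OB(CCCC)CCCC)c3O[Si](C)(C)C(C)(C)C)C=C(C)C[C@@H]2c2ccc(O[Si](C)(C)C(C)(C)C)cc2O[Si](C)(C)C(C)(C)C)cc1O[Si](C)(C)C(C)(C)C
F5 | step 12 | β-hydroxy ketone from 20 and 21 (either configuration at the carbinol carbon) | CC(C)=CCc1c(O[Si](C)(C)C(C)(C)C)cc(C(=O)[C@H]2[C@@H](c3c(O[Si](C)(C)C(C)(C)C)ccc(C(=O)CC(O)c4ccc(O[Si](C)(C)C(C)(C)C)cc4)c3O[Si](C)(C)C(C)(C)C)C=C(C)C[C@@H]2c2ccc(O[Si](C)(C)C(C)(C)C)cc2O[Si](C)(C)C(C)(C)C)cc1O[Si](C)(C)C(C)(C)C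
F6 | step 3 | 5-bromo-2-(3-methylbut-2-en-1-yl)benzene-1,3-diol | CC(C)=CCc1c(O)cc(Br)cc1O
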